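**Plan**

- Cuts: the flavanone C2–aryl bond (to 5,7-bis(benzyloxy)chromone and an arylboronic acid); the luteolin pyranone at O1–C2/C2–C3 and C4–C4a (to an ortho-hydroxyacetophenone and 3,4-bis(benzyloxy)benzaldehyde); luteolin ring A at C5–C6, C7–C8 and C4a–C5 (to an aryl siloxyalkyne and 3-(allyloxy)cyclobutenone).
- Enabling feature: luteolin ring A is a phloroglucinol ring in which C6, the biaryl carbon, lies between the oxygen-bearing C5 and C7 and is para to C8a–O1. An aryl ynol ether supplies C6 and C7(O); an oxygenated vinylketene supplies C5(O), C8, C8a(O) and C4a. The three oxygens arrive differentiated as OH, OSi and O-allyl.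
- Forward order: the catechol ring B of the eriodictyol half is turned into the siloxyalkyne; benzannulation builds luteolin ring A on it; pyranone ring C follows through a chalcone; the aryl bromide becomes a boronic acid and is added to a preformed chromone, which brings in flavanone rings A and C; global debenzylation ends the route.
- Stereochemistry: the single stereocentre, flavanone C2 (S), is set in step 14 by the chiral rhodium catalyst and afterwards meets only neutral hydrogenolysis.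

Key step: step 6

Assumption: the sense of induction in step 14 is taken from rhodium–biaryl bisphosphine additions to cyclic enones, where the (S)-ligand gives the (S)-β-aryl ketone; if a trial with phenylboronic acid and chromone 24 shows the opposite sense, the (R)-ligand is used.

**Route**

Step 1
Reactants: 1 5-bromo-2-hydroxy-3-methoxybenzaldehyde
Product: 2 5-bromo-2,3-dihydroxybenzaldehyde
Conditions: BBr3, CH2Cl2, −78 °C to rt; then H2O
Reagents that add atoms: none
Why: Lewis-acid cleavage of the aryl methyl ether by BBr3 leaves the aldehyde and the aryl bromide intact and frees the second catechol oxygen, so that both can later carry hydrogenolysable benzyl groups.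

Step 2
Reactants: 2 5-bromo-2,3-dihydroxybenzaldehyde
Product: 3 2,3-bis(benzyloxy)-5-bromobenzaldehyde
Conditions: BnBr, K2CO3, DMF, 60 °C
Reagents that add atoms: benzyl bromide, BrCc1ccccc1
Why: Williamson etherification of both phenols gives benzyl ethers that survive every later step and fall together in the final hydrogenolysis.

Step 3
Reactants: 3 2,3-bis(benzyloxy)-5-bromobenzaldehyde
Product: 4 1,2-bis(benzyloxy)-5-bromo-3-ethynylbenzene
Conditions: dimethyl (1-diazo-2-oxopropyl)phosphonate, K2CO3, MeOH/THF, 0 °C to rt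
Reagents that add atoms: dimethyl (1-diazo-2-oxopropyl)phosphonate, COP(=O)(OC)C(=[N+]=[N-])C(C)=O
Why: Ohira–Bestmann homologation (Seyferth–Gilbert type) converts the non-enolisable aryl aldehyde into the terminal alkyne under mild carbonate conditions that do not touch the aryl bromide.

Step 4
Reactants: 4 1,2-bis(benzyloxy)-5-bromo-3-ethynylbenzene
Product: 7 ({[2,3-bis(benzyloxy)-5-bromophenyl]ethynyl}oxy)tri(propan-2-yl)silane, via lithium acetylide 5 (not isolated), via lithium ynolate 6 (not isolated)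
Conditions: LiN(SiMe3)2, THF, −78 °C; t-BuOOLi (from t-BuOOH and LiN(SiMe3)2), −78 to 0 °C; i-Pr3SiOTf, −78 to 0 °C
Reagents that add atoms: tert-butyl hydroperoxide, CC(C)(C)OO; triisopropylsilyl trifluoromethanesulfonate, CC(C)[Si](OS(=O)(=O)C(F)(F)F)(C(C)C)C(C)C
Why: Oxidation of a lithium acetylide by lithium tert-butyl peroxide to the ynolate, followed by O-silylation, is the established way from terminal aryl alkynes to triisopropylsiloxyalkynes, and the amide base avoids bromine–lithium exchange.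

Step 5
Reactants: 8 3-ethoxycyclobut-2-en-1-one
Product: 9 3-(prop-2-en-1-yloxy)cyclobut-2-en-1-one
Conditions: allyl alcohol (excess), TsOH·H2O (cat.), toluene, 4 Å molecular sieves, 40 °C
Reagents that add atoms: prop-2-en-1-ol, C=CCO
Why: Acid-catalysed transetherification of the vinylogous ester (addition–elimination at C3) exchanges ethoxy for allyloxy, placing on the future pyranone oxygen a group that withstands fluoride, base and acid yet is removed by zerovalent palladium in the presence of benzyl ethers and the aryl bromide.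

Step 6
Reactants: 7 ({[2,3-bis(benzyloxy)-5-bromophenyl]ethynyl}oxy)tri(propan-2-yl)silane; 9 3-(prop-2-en-1-yloxy)cyclobut-2-en-1-one
Product: 14 2',3'-bis(benzyloxy)-5'-bromo-4-(prop-2-en-1-yloxy)-6-{[tri(propan-2-yl)silyl]oxy}biphenyl-2-ol, via vinylketene 10 (not isolated), via vinylcyclobutenone 11 (not isolated), via dienylketene 12 (not isolated), via cyclohexadienone 13 (not isolated)
Conditions: toluene, 110 °C, sealed tube; 9 (2 equiv)
Reagents that add atoms: none
Why: Thermal four-electron electrocyclic opening of 9 gives vinylketene 10, whose ketene C=C adds across the electron-rich siloxyalkyne 7 in a polar [2+2] cycloaddition to give the 4-alkenylcyclobutenone 11; a second four-electron opening gives dienylketene 12, which cyclises to dienone 13 and tautomerises to phenol 14. The closest known reaction is the Danheiser benzannulation of cyclobutenones with siloxyalkynes. The benzene ring (luteolin ring A) is closed by a thermal disrotatory six-electron electrocyclisation that joins the ketene carbon to the methylene terminus (C4a–C5), after the [2+2] step has made the C5–C6 and C7–C8 bonds. No stereocentre survives, since the sp3 carbon of racemic 11 is lost on aromatisation. The selectivity needed is regiochemical: the alkyne carbon remote from oxygen, which carries the aryl group, is the nucleophilic terminus and bonds to the ketene carbonyl carbon, so the aryl group ends between the new hydroxyl and the silyloxy group with the allyloxy group para to it. A silyl ynol ether is chosen over an ethyl one because it cannot lose an alkene by retro-ene fragmentation at the reaction temperature and is later removed by fluoride.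

Step 7
Reactants: 14 2',3'-bis(benzyloxy)-5'-bromo-4-(prop-2-en-1-yloxy)-6-{[tri(propan-2-yl)silyl]oxy}biphenyl-2-ol
Product: 16 2,2',3',6-tetrakis(benzyloxy)-5'-bromo-4-(prop-2-en-1-yloxy)biphenyl, via biphenyldiol 15 (not isolated)
Conditions: Bu4NF, THF, 0 °C; then K2CO3, BnBr, DMF, rt
Reagents that add atoms: benzyl bromide, BrCc1ccccc1
Why: Fluoride desilylation and double Williamson benzylation in one flask make the two oxygens that flank the biaryl bond identical benzyl ethers, which renders the two remaining C–H positions of ring A equivalent.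

Step 8
Reactants: 16 2,2',3',6-tetrakis(benzyloxy)-5'-bromo-4-(prop-2-en-1-yloxy)biphenyl
Product: 17 1-[2,2',3',6-tetrakis(benzyloxy)-5'-bromo-4-(prop-2-en-1-yloxy)biphenyl-3-yl]ethan-1-one
Conditions: AcOH, (CF3CO)2O, CH2Cl2, 0 °C to rt
Reagents that add atoms: acetic acid, CC(=O)O
Why: Friedel–Crafts acylation by the mixed acetic trifluoroacetic anhydride takes place on the trialkoxybenzene ring, the most nucleophilic arene present, at either of its two equivalent C–H positions and stops after one acylation because the ketone deactivates the ring.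

Step 9
Reactants: 17 1-[2,2',3',6-tetrakis(benzyloxy)-5'-bromo-4-(prop-2-en-1-yloxy)biphenyl-3-yl]ethan-1-one
Product: 18 1-[2,2',3',6-tetrakis(benzyloxy)-5'-bromo-4-hydroxybiphenyl-3-yl]ethan-1-one
Conditions: Pd(PPh3)4 (cat.), morpholine, THF, rt
Reagents that add atoms: none
Why: Tsuji–Trost deallylation with morpholine as allyl acceptor frees only the oxygen para to the biaryl bond as a hydrogen-bonded ortho-hydroxy ketone, while benzyl ethers and the electron-rich aryl bromide do not react with zerovalent palladium at room temperature.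

Step 10
Reactants: 18 1-[2,2',3',6-tetrakis(benzyloxy)-5'-bromo-4-hydroxybiphenyl-3-yl]ethan-1-one; 19 3,4-bis(benzyloxy)benzaldehyde
Product: 20 (E)-1-[2,2',3',6-tetrakis(benzyloxy)-5'-bromo-4-hydroxybiphenyl-3-yl]-3-[3,4-bis(benzyloxy)phenyl]prop-2-en-1-one
Conditions: KOH, EtOH/THF, rt
Reagents that add atoms: none
Why: Claisen–Schmidt aldol condensation of the methyl ketone with the non-enolisable aldehyde gives the (E)-2'-hydroxychalcone that carries all carbons of the luteolin half.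

Step 11
Reactants: 20 (E)-1-[2,2',3',6-tetrakis(benzyloxy)-5'-bromo-4-hydroxybiphenyl-3-yl]-3-[3,4-bis(benzyloxy)phenyl]prop-2-en-1-one
Product: 21 5,7-bis(benzyloxy)-6-[2,3-bis(benzyloxy)-5-bromophenyl]-2-[3,4-bis(benzyloxy)phenyl]-4H-chromen-4-one
Conditions: I2 (cat.), DMSO, 120 °C
Reagents that add atoms: none
Why: Iodine-catalysed oxidative cyclisation in DMSO (oxa-Michael closure, α-iodination and loss of HI) turns the 2'-hydroxychalcone into the flavone, and since only the oxygen para to the biaryl bond is free the aryl group ends at C6 and not at C8.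

Step 12
Reactants: 21 5,7-bis(benzyloxy)-6-[2,3-bis(benzyloxy)-5-bromophenyl]-2-[3,4-bis(benzyloxy)phenyl]-4H-chromen-4-one
Product: 22 {3,4-bis(benzyloxy)-5-[5,7-bis(benzyloxy)-2-(3,4-bis(benzyloxy)phenyl)-4-oxo-4H-chromen-6-yl]phenyl}boronic acid
Conditions: B2(OH)4, KOAc, Pd(XPhos)(2'-aminobiphenyl-2-yl)Cl (cat.), XPhos, EtOH/THF, 80 °C
Reagents that add atoms: tetrahydroxydiboron, OB(O)B(O)O
Why: Miyaura-type palladium-catalysed borylation with tetrahydroxydiboron converts the unhindered aryl bromide directly into the boronic acid under weakly basic conditions that the flavone tolerates.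

Step 13
Reactants: 23 5,7-dihydroxy-4H-chromen-4-one
Product: 24 5,7-bis(benzyloxy)-4H-chromen-4-one
Conditions: BnBr, K2CO3, DMF, 70 °C
Reagents that add atoms: benzyl bromide, BrCc1ccccc1
Why: Williamson benzylation of both phenols (the chelated 5-hydroxyl needs the heating) gives a chromone acceptor free of acidic protons and protected like the rest of the molecule.

Step 14
Reactants: 22 {3,4-bis(benzyloxy)-5-[5,7-bis(benzyloxy)-2-(3,4-bis(benzyloxy)phenyl)-4-oxo-4H-chromen-6-yl]phenyl}boronic acid; 24 5,7-bis(benzyloxy)-4H-chromen-4-one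
Product: 25 (2S)-5,7-bis(benzyloxy)-2-{3,4-bis(benzyloxy)-5-[5,7-bis(benzyloxy)-2-(3,4-bis(benzyloxy)phenyl)-4-oxo-4H-chromen-6-yl]phenyl}-2,3-dihydro-4H-chromen-4-one
Conditions: [Rh(OH)(cod)]2 (cat.), (S)-(6,6'-dimethoxybiphenyl-2,2'-diyl)bis[bis(3,4,5-trifluorophenyl)phosphane], toluene/H2O, 40 °C; 24 (2 equiv)
Reagents that add atoms: none
Why: Hayashi–Miyaura rhodium-catalysed asymmetric 1,4-addition of the arylboronic acid to the chromone forms the C2–aryl bond, the (S)-bisphosphine on rhodium selects the enone face and so sets C2 as S, and the base-free hydroxorhodium conditions avoid retro-oxa-Michael racemisation.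

Step 15
Reactants: 25 (2S)-5,7-bis(benzyloxy)-2-{3,4-bis(benzyloxy)-5-[5,7-bis(benzyloxy)-2-(3,4-bis(benzyloxy)phenyl)-4-oxo-4H-chromen-6-yl]phenyl}-2,3-dihydro-4H-chromen-4-one
Product: 26 (2S)-2-{3-[2-(3,4-dihydroxyphenyl)-5,7-dihydroxy-4-oxo-4H-chromen-6-yl]-4,5-dihydroxyphenyl}-5,7-dihydroxy-2,3-dihydro-4H-chromen-4-one
Conditions: H2 (1 atm), Pd/C, THF/MeOH, rt
Reagents that add atoms: none
Why: Catalytic hydrogenolysis removes all eight benzyl ethers under neutral conditions, so the base-sensitive flavanone stereocentre is not epimerised and no strong acid can trigger migration of the C6 aryl group.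

**Compound list**

1 | 5-bromo-2-hydroxy-3-methoxybenzaldehyde | COc1cc(Br)cc(C=O)c1O | starting material
2 | 5-bromo-2,3-dihydroxybenzaldehyde | O=Cc1cc(Br)cc(O)c1O | intermediate
3 | 2,3-bis(benzyloxy)-5-bromobenzaldehyde | O=Cc1cc(Br)cc(OCc2ccccc2)c1OCc1ccccc1 | intermediate
4 | 1,2-bis(benzyloxy)-5-bromo-3-ethynylbenzene | C#Cc1cc(Br)cc(OCc2ccccc2)c1OCc1ccccc1 | intermediate
5 | lithium [2,3-bis(benzyloxy)-5-bromophenyl]acetylide | [Li]C#Cc1cc(Br)cc(OCc2ccccc2)c1OCc1ccccc1 | intermediate (not isolated)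
6 | lithium 2-[2,3-bis(benzyloxy)-5-bromophenyl]ethyn-1-olate | [Li+].[O-]C#Cc1cc(Br)cc(OCc2ccccc2)c1OCc1ccccc1 | intermediate (not isolated)
7 | ({[2,3-bis(benzyloxy)-5-bromophenyl]ethynyl}oxy)tri(propan-2-yl)silane | CC(C)[Si](OC#Cc1cc(Br)cc(OCc2ccccc2)c1OCc1ccccc1)(C(C)C)C(C)C | intermediate
8 | 3-ethoxycyclobut-2-en-1-one | CCOC1=CC(=O)C1 | starting material
9 | 3-(prop-2-en-1-yloxy)cyclobut-2-en-1-one | C=CCOC1=CC(=O)C1 | intermediate
10 | 3-(prop-2-en-1-yloxy)buta-1,3-dien-1-one (vinylketene) | C=CCOC(=C)C=C=O | intermediate (not isolated)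
11 | 2-[2,3-bis(benzyloxy)-5-bromophenyl]-4-[1-(prop-2-en-1-yloxy)ethenyl]-3-{[tri(propan-2-yl)silyl]oxy}cyclobut-2-en-1-one (racemic) | C=CCOC(=C)C1C(=O)C(c2cc(Br)cc(OCc3ccccc3)c2OCc2ccccc2)=C1O[Si](C(C)C)(C(C)C)C(C)C | intermediate (not isolated)
12 | 2-[2,3-bis(benzyloxy)-5-bromophenyl]-5-(prop-2-en-1-yloxy)-3-{[tri(propan-2-yl)silyl]oxy}hexa-1,3,5-trien-1-one (dienylketene, ketene carbon and alkenyl group cis) | C=CCOC(=C)\C=C(O[Si](C(C)C)(C(C)C)C(C)C)/C(=C=O)c1cc(Br)cc(OCc2ccccc2)c1OCc1ccccc1 | intermediate (not isolated)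
13 | 2-[2,3-bis(benzyloxy)-5-bromophenyl]-5-(prop-2-en-1-yloxy)-3-{[tri(propan-2-yl)silyl]oxy}cyclohexa-2,4-dien-1-one | O=C1CC(OCC=C)=CC(O[Si](C(C)C)(C(C)C)C(C)C)=C1c1cc(Br)cc(OCc2ccccc2)c1OCc1ccccc1 | intermediate (not isolated)
14 | 2',3'-bis(benzyloxy)-5'-bromo-4-(prop-2-en-1-yloxy)-6-{[tri(propan-2-yl)silyl]oxy}biphenyl-2-ol | C=CCOc1cc(O)c(-c2cc(Br)cc(OCc3ccccc3)c2OCc2ccccc2)c(O[Si](C(C)C)(C(C)C)C(C)C)c1 | intermediate
15 | 2',3'-bis(benzyloxy)-5'-bromo-4-(prop-2-en-1-yloxy)biphenyl-2,6-diol | C=CCOc1cc(O)c(-c2cc(Br)cc(OCc3ccccc3)c2OCc2ccccc2)c(O)c1 | intermediate (not isolated)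
16 | 2,2',3',6-tetrakis(benzyloxy)-5'-bromo-4-(prop-2-en-1-yloxy)biphenyl | C=CCOc1cc(OCc2ccccc2)c(-c2cc(Br)cc(OCc3ccccc3)c2OCc2ccccc2)c(OCc2ccccc2)c1 | intermediate
17 | 1-[2,2',3',6-tetrakis(benzyloxy)-5'-bromo-4-(prop-2-en-1-yloxy)biphenyl-3-yl]ethan-1-one | CC(=O)c1c(OCC=C)cc(OCc2ccccc2)c(-c2cc(Br)cc(OCc3ccccc3)c2OCc2ccccc2)c1OCc1ccccc1 | intermediate
18 | 1-[2,2',3',6-tetrakis(benzyloxy)-5'-bromo-4-hydroxybiphenyl-3-yl]ethan-1-one | CC(=O)c1c(O)cc(OCc2ccccc2)c(-c2cc(Br)cc(OCc3ccccc3)c2OCc2ccccc2)c1OCc1ccccc1 | intermediate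
19 | 3,4-bis(benzyloxy)benzaldehyde | O=Cc1ccc(OCc2ccccc2)c(OCc2ccccc2)c1 | starting material
20 | (E)-1-[2,2',3',6-tetrakis(benzyloxy)-5'-bromo-4-hydroxybiphenyl-3-yl]-3-[3,4-bis(benzyloxy)phenyl]prop-2-en-1-one | O=C(/C=C/c1ccc(OCc2ccccc2)c(OCc2ccccc2)c1)c1c(O)cc(OCc2ccccc2)c(-c2cc(Br)cc(OCc3ccccc3)c2OCc2ccccc2)c1OCc1ccccc1 | intermediate
21 | 5,7-bis(benzyloxy)-6-[2,3-bis(benzyloxy)-5-bromophenyl]-2-[3,4-bis(benzyloxy)phenyl]-4H-chromen-4-one | Brc1cc(OCc2ccccc2)c(OCc2ccccc2)c(-c2c(OCc3ccccc3)cc3oc(-c4ccc(OCc5ccccc5)c(OCc5ccccc5)c4)cc(=O)c3c2OCc2ccccc2)c1 | intermediate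
22 | {3,4-bis(benzyloxy)-5-[5,7-bis(benzyloxy)-2-(3,4-bis(benzyloxy)phenyl)-4-oxo-4H-chromen-6-yl]phenyl}boronic acid | OB(O)c1cc(OCc2ccccc2)c(OCc2ccccc2)c(-c2c(OCc3ccccc3)cc3oc(-c4ccc(OCc5ccccc5)c(OCc5ccccc5)c4)cc(=O)c3c2OCc2ccccc2)c1 | intermediate
23 | 5,7-dihydroxy-4H-chromen-4-one | O=c1ccoc2cc(O)cc(O)c12 | starting material
24 | 5,7-bis(benzyloxy)-4H-chromen-4-one | O=c1ccoc2cc(OCc3ccccc3)cc(OCc3ccccc3)c12 | intermediate
25 | (2S)-5,7-bis(benzyloxy)-2-{3,4-bis(benzyloxy)-5-[5,7-bis(benzyloxy)-2-(3,4-bis(benzyloxy)phenyl)-4-oxo-4H-chromen-6-yl]phenyl}-2,3-dihydro-4H-chromen-4-one | O=C1C[C@@H](c2cc(OCc3ccccc3)c(OCc3ccccc3)c(-c3c(OCc4ccccc4)cc4oc(-c5ccc(OCc6ccccc6)c(OCc6ccccc6)c5)cc(=O)c4c3OCc3ccccc3)c2)Oc2cc(OCc3ccccc3)cc(OCc3ccccc3)c21 | intermediate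
26 | (2S)-2-{3-[2-(3,4-dihydroxyphenyl)-5,7-dihydroxy-4-oxo-4H-chromen-6-yl]-4,5-dihydroxyphenyl}-5,7-dihydroxy-2,3-dihydro-4H-chromen-4-one | O=C1C[C@@H](c2cc(O)c(O)c(-c3c(O)cc4oc(-c5ccc(O)c(O)c5)cc(=O)c4c3O)c2)Oc2cc(O)cc(O)c21 | target

**Step count**

Total steps: 15. Longest linear sequence: 13 steps (steps 1–4, 6–12, 14 and 15); steps 5 and 13 prepare the two side partners.

**Steps most likely to fail**

1. Step 6. Ring opening of the donor-stabilised cyclobutenone may be too slow at a temperature the allyl enol ether tolerates, so that Claisen rearrangement, ketene oligomerisation or acylation of the product phenol by the ketene outruns capture by the siloxyalkyne. The fallback forms the biaryl bond by Suzuki–Miyaura coupling at the flavone stage; it sets out from aldehyde 3 and returns at flavone bromide 21. Pinnick oxidation of 3 (NaClO2, NaH2PO4, 2-methylbut-2-ene) gives 2,3-bis(benzyloxy)-5-bromobenzoic acid F1. Decarboxylative iodination of this ortho-alkoxybenzoic acid (I2, K3PO4, MeCN, heat) gives 1,2-bis(benzyloxy)-5-bromo-3-iodobenzene F2. Selective iodine–magnesium exchange (i-PrMgCl·LiCl, −40 °C), B(OMe)3 and acidic work-up give [2,3-bis(benzyloxy)-5-bromophenyl]boronic acid F3. In parallel, commercial luteolin is tribenzylated (BnBr, K2CO3, acetone) to 7-(benzyloxy)-2-[3,4-bis(benzyloxy)phenyl]-5-hydroxy-4H-chromen-4-one F4, iodinated at C6 next to the free 5-hydroxyl (benzyltrimethylammonium dichloroiodate, CaCO3, CH2Cl2/MeOH) to 7-(benzyloxy)-2-[3,4-bis(benzyloxy)phenyl]-5-hydroxy-6-iodo-4H-chromen-4-one F5, and 5-O-benzylated (BnBr, K2CO3, DMF) to 5,7-bis(benzyloxy)-2-[3,4-bis(benzyloxy)phenyl]-6-iodo-4H-chromen-4-one F6. Coupling of F6 with F3 (Pd(OAc)2, SPhos, K3PO4, toluene/H2O), in which the aryl iodide reacts before the bromide, gives 21.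

2. Step 14. Protodeboronation of the bulky boronic acid may outrun aryl transfer to rhodium, or face discrimination on the 5-substituted chromone may be poorer than on simpler chromones. The fallback builds the flavanone through a chalcone and separates the enantiomers; it sets out from bromide 21 and returns at 25. Palladium-catalysed formylation of 21 (Pd(OAc)2, 1,4-bis(diphenylphosphino)butane, N-formylsaccharin, Et3SiH, Na2CO3, DMF, 80 °C) gives 3,4-bis(benzyloxy)-5-[5,7-bis(benzyloxy)-2-(3,4-bis(benzyloxy)phenyl)-4-oxo-4H-chromen-6-yl]benzaldehyde F7. Claisen–Schmidt condensation with commercial 1-[2,4-bis(benzyloxy)-6-hydroxyphenyl]ethan-1-one F8 (KOH, EtOH/THF) gives the 2'-hydroxychalcone F9. Oxa-Michael closure (NaOAc, EtOH, reflux) gives the racemic flavanone F10, and preparative HPLC on a chiral stationary phase delivers 25.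

3. Step 5. Acid may hydrolyse or open the strained vinylogous ester faster than it exchanges the alkoxy group. The fallback alkylates the free dione instead; it sets out from 8 and returns at 9. Hydrolysis of 8 (aqueous CF3CO2H, 0 °C) gives cyclobutane-1,3-dione F11, and Mitsunobu O-alkylation of this acidic dione with allyl alcohol (PPh3, diisopropyl azodicarboxylate, THF, 0 °C) gives 9.

**Further compounds**

F1 | step 6 | 2,3-bis(benzyloxy)-5-bromobenzoic acid | OC(=O)c1cc(Br)cc(OCc2ccccc2)c1OCc1ccccc1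
F2 | step 6 | 1,2-bis(benzyloxy)-5-bromo-3-iodobenzene | Ic1cc(Br)cc(OCc2ccccc2)c1OCc1ccccc1
F3 | step 6 | [2,3-bis(benzyloxy)-5-bromophenyl]boronic acid | OB(O)c1cc(Br)cc(OCc2ccccc2)c1OCc1ccccc1
F4 | step 6 | 7-(benzyloxy)-2-[3,4-bis(benzyloxy)phenyl]-5-hydroxy-4H-chromen-4-one | O=c1cc(-c2ccc(OCc3ccccc3)c(OCc3ccccc3)c2)oc2cc(OCc3ccccc3)cc(O)c12
F5 | step 6 | 7-(benzyloxy)-2-[3,4-bis(benzyloxy)phenyl]-5-hydroxy-6-iodo-4H-chromen-4-one | O=c1cc(-c2ccc(OCc3ccccc3)c(OCc3ccccc3)c2)oc2cc(OCc3ccccc3)c(I)c(O)c12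
F6 | step 6 | 5,7-bis(benzyloxy)-2-[3,4-bis(benzyloxy)phenyl]-6-iodo-4H-chromen-4-one | O=c1cc(-c2ccc(OCc3ccccc3)c(OCc3ccccc3)c2)oc2cc(OCc3ccccc3)c(I)c(OCc3ccccc3)c12
F7 | step 14 | 3,4-bis(benzyloxy)-5-[5,7-bis(benzyloxy)-2-(3,4-bis(benzyloxy)phenyl)-4-oxo-4H-chromen-6-yl]benzaldehyde | O=Cc1cc(OCc2ccccc2)c(OCc2ccccc2)c(-c2c(OCc3ccccc3)cc3oc(-c4ccc(OCc5ccccc5)c(OCc5ccccc5)c4)cc(=O)c3c2OCc2ccccc2)c1
F8 | step 14 | 1-[2,4-bis(benzyloxy)-6-hydroxyphenyl]ethan-1-one | CC(=O)c1c(O)cc(OCc2ccccc2)cc1OCc1ccccc1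
F9 | step 14 | (E)-1-[2,4-bis(benzyloxy)-6-hydroxyphenyl]-3-{3,4-bis(benzyloxy)-5-[5,7-bis(benzyloxy)-2-(3,4-bis(benzyloxy)phenyl)-4-oxo-4H-chromen-6-yl]phenyl}prop-2-en-1-one | O=C(/C=C/c1cc(OCc2ccccc2)c(OCc2ccccc2)c(-c2c(OCc3ccccc3)cc3oc(-c4ccc(OCc5ccccc5)c(OCc5ccccc5)c4)cc(=O)c3c2OCc2ccccc2)c1)c1c(O)cc(OCc2ccccc2)cc1OCc1ccccc1
F10 | step 14 | racemic 5,7-bis(benzyloxy)-2-{3,4-bis(benzyloxy)-5-[5,7-bis(benzyloxy)-2-(3,4-bis(benzyloxy)phenyl)-4-oxo-4H-chromen-6-yl]phenyl}-2,3-dihydro-4H-chromen-4-one | O=C1CC(c2cc(OCc3ccccc3)c(OCc3ccccc3)c(-c3c(OCc4ccccc4)cc4oc(-c5ccc(OCc6ccccc6)c(OCc6ccccc6)c5)cc(=O)c4c3OCc3ccccc3)c2)Oc2cc(OCc3ccccc3)cc(OCc3ccccc3)c21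
F11 | step 5 | cyclobutane-1,3-dione | O=C1CC(=O)C1
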